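The route rests on cutting the trione half through its arene. Ring B (C4a, C5–C8, C8a) carries O, O, H, O on C5–C8, the pattern a carbene benzannulation writes. The carbocycle C1–C4, C4a, C8a can exist beforehand as a cyclohexene that already holds the quaternary carbinol C2. In one operation a cyclohexenyl(methoxy)carbene chromium complex (carbene carbon C8 on C8a), ethoxyacetylene (C7, C6) and one CO ligand (C5) form C7–C8, C5–C6 and C4a–C5 and close ring B. The precursor is an enantioenriched monocycle with C2 masked as a silyl ether. C1, C3 and C4 are then oxygenated before the ether bond to chloroquinone A is made.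

Key step: step 6

Numbering: the trione half (half B) keeps the target numbers C1–C8a throughout. In the quinone half (half A) C1 is the carbonyl next to the ether carbon C2, C3 carries ethyl, and oxygen sits on C5, C7 and C8.

Assumption: (S,S)-QuinoxP* is taken to deliver boron to the enone face that gives (S)-5. If the sense is the opposite, the equally available (R,R)-ligand is used.

Remark on descriptors: the target is S at C2. The same spatial arrangement reads S in boronate 5, R in 6–38 and S again in 39 and 40, only because substituent priorities change.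

Remarks on design:
- **Half A regiochemistry.** In half A the ethyl carbon must lie next to the carbonyl that is peri to the isolated oxygen (C5–O). α-Ethylation of a preformed 5,7,8-trimethoxy-1-tetralone would put it on the wrong side, so the ethyl group is built into the open chain (steps 13, 14).
- **Order of oxidation and coupling.** A C4 ketone beside C3H2 with a leaving group on C2 would eliminate to a naphthoquinone. A C3=C4 alkene beside the quinonyl ether would be an allyl vinyl ether. C3 and C4 are therefore oxygenated first and carried through the coupling as an acetonide.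

Step 1
Reactants: 1 3-ethoxycyclohex-2-en-1-one; 2 ethylmagnesium bromide
Product: 4 3-ethylcyclohex-2-en-1-one, via bromomagnesium alkoxide adduct 3 (not isolated)
Conditions: EtMgBr (1.3 equiv), THF, 0 °C to rt; then 1 M aq. HCl, rt
Reagents that add atoms: ethylmagnesium bromide CC[Mg]Br; water O
Why: Stork–Danheiser sequence: 1,2-addition of the Grignard reagent to the vinylogous ester, then acid-induced loss of water and hydrolysis of the enol ether, should give the transposed 3-ethyl enone, and no stereocentre is formed.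

Step 2
Reactants: 4 3-ethylcyclohex-2-en-1-one
Product: 6 (R)-3-ethyl-3-hydroxycyclohexan-1-one, via (S)-β-boryl ketone 5 (not isolated)
Conditions: B2pin2 (1.3 equiv), [Cu(MeCN)4]PF6 (5 mol%), (S,S)-QuinoxP* (6 mol%), LiOt-Bu (10 mol%), DMSO, rt; aqueous work-up; NaBO3·4H2O, THF/H2O, rt
Reagents that add atoms: bis(pinacolato)diboron CC1(C)OB(OC1(C)C)B1OC(C)(C)C(C)(C)O1 (boryl group of 5 only); sodium perborate [Na+].[Na+].O[B-]1(O)OO[B-](O)(O)OO1 (hydroxyl oxygen of 6)
Why: Copper-catalysed enantioselective conjugate borylation of a β-substituted cyclic enone, in which the chiral bisphosphine on the copper boryl species decides the enone face and so sets quaternary C2, is followed by perborate oxidation, whose 1,2-shift from boron to oxygen retains configuration and is mild enough to spare the β-hydroxy ketone from retro-aldol opening.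

Step 3
Reactants: 6 (R)-3-ethyl-3-hydroxycyclohexan-1-one
Product: 7 (R)-3-ethyl-3-(triethylsilyloxy)cyclohexan-1-one
Conditions: Et3SiOTf (1.2 equiv), 2,6-lutidine, CH2Cl2, −78 to 0 °C
Reagents that add atoms: triethylsilyl triflate CC[Si](CC)(CC)OS(=O)(=O)C(F)(F)F
Why: Silylation of a tertiary alcohol with a silyl triflate and a hindered pyridine base, run cold so that the β-hydroxy ketone neither dehydrates nor forms an enol silane, leaves C2 untouched.

Step 4
Reactants: 7 (R)-3-ethyl-3-(triethylsilyloxy)cyclohexan-1-one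
Product: 8 2,4,6-triisopropylbenzenesulfonylhydrazone of 7
Conditions: 2,4,6-triisopropylbenzenesulfonohydrazide (1.05 equiv), THF, rt, no acid
Reagents that add atoms: 2,4,6-triisopropylbenzenesulfonohydrazide CC(C)c1cc(C(C)C)c(S(=O)(=O)NN)c(C(C)C)c1
Why: Hydrazone condensation without acid catalyst, possible because the ketone is unhindered, avoids elimination of the β-silyloxy group and should place the sulfonamide arm on the side of the open methylene C4a.

Step 5
Reactants: 8 2,4,6-triisopropylbenzenesulfonylhydrazone of 7; 9 hexacarbonylchromium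
Product: 12 pentacarbonyl{[(5R)-5-ethyl-5-(triethylsilyloxy)cyclohex-1-en-1-yl](methoxy)carbene}chromium, via vinyllithium 10 (not isolated), via lithium acylchromate 11 (not isolated)
Conditions: n-BuLi (2.1 equiv), THF, −78 to 0 °C; Cr(CO)6, THF, 0 °C to rt; evaporate; Me3OBF4, CH2Cl2, 0 °C to rt
Reagents that add atoms: hexacarbonylchromium O=C=[Cr](=C=O)(=C=O)(=C=O)(=C=O)=C=O; trimethyloxonium tetrafluoroborate C[O+](C)C.F[B-](F)(F)F; n-butyllithium CCCC[Li] (lithium of 10 and 11 only)
Why: Shapiro reaction joined to the Fischer carbene synthesis: the second deprotonation is directed syn to the sulfonamide nitrogen and to the open methylene C4a rather than to C1 beside the quaternary centre, loss of sulfinate and N2 gives vinyllithium 10 with the C4a=C8a alkene, 10 adds to a CO ligand of Cr(CO)6, and the Meerwein salt methylates acylate 11 on oxygen.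

Step 6
Reactants: 12 pentacarbonyl{[(5R)-5-ethyl-5-(triethylsilyloxy)cyclohex-1-en-1-yl](methoxy)carbene}chromium; 13 ethoxyacetylene
Product: 15 (R)-6-ethoxy-2-ethyl-5-hydroxy-8-methoxy-2-(triethylsilyloxy)tetralin, via tricarbonylchromium arene complex 14 (not isolated)
Conditions: 13 (2 equiv, slow addition), degassed THF (0.05 M), 50 °C, Ar; then air, Et2O, rt
Reagents that add atoms: ethoxyacetylene C#COCC
Why: Dötz benzannulation of an alkenyl Fischer carbene complex: after loss of one CO, or by direct polar attack of the ynol ether, the alkyne inserts with its unsubstituted, nucleophilic CH terminus on the electrophilic carbene carbon C8, so that C6 with its ethoxy group becomes the new metal-bound carbon. A CO ligand then migrates onto C6 to give a chromium-bound dienylketene whose ketene carbon C5 closes on the ring alkene carbon C4a by six-electron electrocyclisation, the only ring closure of the step, and enolisation of the cyclohexadienone gives the phenol as complex 14, from which air removes the metal. The closest known class is the benzannulation of cycloalkenyl(methoxy)carbene chromium complexes with terminal alkynes, which rarely divert to indene, furan or cyclobutenone products, whereas alkoxyalkynes are seldom-used partners, and this is where the route places its risk. The step needs one regiochemical outcome, ethoxy on C6 and hydrogen on C7, and both the steric rule (larger alkyne substituent next to the CO-derived carbon) and the polarity of the ynol ether point that way. The site of ring fusion is fixed because C4a is the only alkene terminus available and carries the hydrogen needed for aromatisation. No stereocentre is formed, and C2 lies two bonds from the reacting alkene, is masked as a silyl ether and is not touched.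

Step 7
Reactants: 15 (R)-6-ethoxy-2-ethyl-5-hydroxy-8-methoxy-2-(triethylsilyloxy)tetralin
Product: 16 (R)-6-ethoxy-2-ethyl-5,8-dimethoxy-2-(triethylsilyloxy)tetralin
Conditions: MeI, K2CO3, acetone, 50 °C, Ar
Reagents that add atoms: iodomethane CI
Why: Williamson methylation of the air-sensitive phenol under weak base leaves the silyl ether alone and turns ring B into a trialkoxyarene ready for hydride abstraction.

Step 8
Reactants: 16 (R)-6-ethoxy-2-ethyl-5,8-dimethoxy-2-(triethylsilyloxy)tetralin
Product: 18 (R)-6-ethoxy-2-ethyl-5,8-dimethoxy-2-(triethylsilyloxy)-3,4-dihydronaphthalen-1(2H)-one, via C1 benzylic alcohol 17 (not isolated)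
Conditions: DDQ (2.3 equiv), CH2Cl2/pH 7 phosphate buffer (10:1), 0 °C to rt
Reagents that add atoms: water O
Why: DDQ benzylic oxidation in wet medium, as in the conversion of 6-alkoxytetralins into 1-tetralones: hydride should leave C1 because that cation is stabilised by the para ethoxy group on C6 and the ortho methoxy group on C8 whereas a C4 cation has only one ortho donor, and water capture plus a second oxidation give the aryl ketone under buffered conditions that the silyl ether tolerates.

Step 9
Reactants: 18 (R)-6-ethoxy-2-ethyl-5,8-dimethoxy-2-(triethylsilyloxy)-3,4-dihydronaphthalen-1(2H)-one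
Product: 20 (R)-6-ethoxy-2-ethyl-5,8-dimethoxy-2-(triethylsilyloxy)naphthalen-1(2H)-one, via C4 benzylic bromide 19 (not isolated)
Conditions: NBS (1.05 equiv), AIBN (cat.), PhCF3, 80 °C; then DBU, 0 °C to rt
Reagents that add atoms: N-bromosuccinimide O=C1CCC(=O)N1Br (bromine of 19 only)
Why: Wohl–Ziegler bromination of the only remaining benzylic methylene followed by E2 loss of HBr is the usual way from 2,2-disubstituted 1-tetralones to naphthalen-1(2H)-ones, the C1 ketone prevents the new alkene from aromatising by loss of the C2 oxygen, and ring position C7 is shielded by two flanking alkoxy groups that are engaged in conjugation with that ketone.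

Step 10
Reactants: 20 (R)-6-ethoxy-2-ethyl-5,8-dimethoxy-2-(triethylsilyloxy)naphthalen-1(2H)-one
Product: 21 (2R,3S,4S)-6-ethoxy-2-ethyl-3,4-dihydroxy-5,8-dimethoxy-2-(triethylsilyloxy)-3,4-dihydronaphthalen-1(2H)-one
Conditions: K2OsO4·2H2O (2 mol%), NMO, acetone/H2O, rt
Reagents that add atoms: N-methylmorpholine N-oxide C[N+]1([O-])CCOCC1; water O
Why: Upjohn dihydroxylation of the styrene-type alkene is a syn addition expected on the face anti to the allylic silyloxy group, and since both new centres are erased in step 21 the facial outcome does not matter for the target, although the trans C2–O/C3–O relation should later hinder migration of the quinonyl group.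

Step 11
Reactants: 21 (2R,3S,4S)-6-ethoxy-2-ethyl-3,4-dihydroxy-5,8-dimethoxy-2-(triethylsilyloxy)-3,4-dihydronaphthalen-1(2H)-one
Product: 22 3,4-O-isopropylidene derivative of 21
Conditions: 2,2-dimethoxypropane, PPTS (cat.), CH2Cl2, rt
Reagents that add atoms: 2,2-dimethoxypropane COC(C)(C)OC
Why: Acid-catalysed transketalisation ties the cis-diol into a five-membered acetonide, so that at the coupling stage C3 and C4 carry their oxygen but offer neither an acidic C3–H next to a carbonyl group nor an alkene.

Step 12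
Reactants: 22 3,4-O-isopropylidene derivative of 21
Product: 23 (2R,3S,4S)-6-ethoxy-2-ethyl-2-hydroxy-3,4-(isopropylidenedioxy)-5,8-dimethoxy-3,4-dihydronaphthalen-1(2H)-one
Conditions: HF·pyridine, pyridine, THF, 0 °C to rt
Reagents that add atoms: none
Why: Fluoride-driven cleavage of the triethylsilyl ether in a buffered, weakly acidic medium spares the acetonide and avoids base-induced α-ketol shifts at C2.

Step 13
Reactants: 24 1,2,4-trimethoxybenzene; 25 butanoic anhydride
Product: 26 1-(2,4,5-trimethoxyphenyl)butan-1-one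
Conditions: (PrCO)2O (1.2 equiv), Sc(OTf)3 (5 mol%), MeNO2, 50 °C
Reagents that add atoms: butanoic anhydride CCCC(=O)OC(=O)CCC
Why: Friedel–Crafts acylation of the very electron-rich arene goes to C5 of 24, para to the 2-methoxy group, and a catalytic metal triflate avoids the ortho-demethylation that aluminium halides can cause.

Step 14
Reactants: 26 1-(2,4,5-trimethoxyphenyl)butan-1-one; 27 tert-butyl bromoacetate
Product: 29 tert-butyl 3-(2,4,5-trimethoxybenzoyl)pentanoate (racemic), via lithium enolate 28 (not isolated)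
Conditions: LiN(SiMe3)2 (1.1 equiv), THF, −78 °C; 27, −78 to 0 °C
Reagents that add atoms: tert-butyl bromoacetate CC(C)(C)OC(=O)CBr; LiN(SiMe3)2 [Li]N([Si](C)(C)C)[Si](C)(C)C (lithium of 28 only)
Why: Enolate alkylation with a reactive α-bromo ester puts the ethyl-bearing carbon (future C3) next to the carbon that becomes C4, peri to the isolated 5-methoxy group, which is the regiochemistry the target demands, and the new stereocentre is racemic and is erased in step 17.

Step 15
Reactants: 29 tert-butyl 3-(2,4,5-trimethoxybenzoyl)pentanoate (racemic)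
Product: 30 3-[(2,4,5-trimethoxyphenyl)methyl]pentanoic acid (racemic)
Conditions: Et3SiH (3 equiv), CF3CO2H/CH2Cl2, 0 °C to rt
Reagents that add atoms: none
Why: Ionic hydrogenation reduces the electron-rich aryl ketone to the methylene group by way of its well-stabilised benzylic cation, and the same acid cleaves the tert-butyl ester.

Step 16
Reactants: 30 3-[(2,4,5-trimethoxyphenyl)methyl]pentanoic acid (racemic)
Product: 32 3-ethyl-5,7,8-trimethoxy-3,4-dihydronaphthalen-1(2H)-one (racemic), via mixed trifluoroacetic anhydride 31 (not isolated)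
Conditions: (CF3CO)2O (2 equiv), CH2Cl2, 0 °C to rt
Reagents that add atoms: trifluoroacetic anhydride O=C(OC(=O)C(F)(F)F)C(F)(F)F (trifluoroacetyl group of 31 only)
Why: Intramolecular Friedel–Crafts acylation through the mixed anhydride closes the six-membered ring at the only free ortho position, which is activated by its neighbouring methoxy group.

Step 17
Reactants: 32 3-ethyl-5,7,8-trimethoxy-3,4-dihydronaphthalen-1(2H)-one (racemic)
Product: 34 3-ethyl-2-hydroxy-5,7,8-trimethoxy-1,4-naphthoquinone, via potassium quinonolate 33 (not isolated)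
Conditions: KOt-Bu (4 equiv), O2 (1 atm), t-BuOH, 30 °C; then 1 M aq. HCl
Reagents that add atoms: dioxygen O=O; KOt-Bu CC(C)(C)[O-].[K+] (potassium of 33 only)
Why: Base-mediated autoxidation of a 1-tetralone oxygenates the C2 enolate to the 1,2-dione and, after enolisation, the benzylic C4, so that the hydroxyl group ends up on C2 next to the original carbonyl C1 (peri to the 7,8-dimethoxy side) and ethyl on C3.

Step 18
Reactants: 34 3-ethyl-2-hydroxy-5,7,8-trimethoxy-1,4-naphthoquinone
Product: 35 2-chloro-3-ethyl-5,7,8-trimethoxy-1,4-naphthoquinone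
Conditions: (COCl)2 (2 equiv), DMF (cat.), CH2Cl2, 0 °C to rt
Reagents that add atoms: oxalyl chloride O=C(Cl)C(=O)Cl
Why: The hydroxyquinone is a vinylogous carboxylic acid and should be turned into the vinylogous acid chloride by the Vilsmeier-type chloroiminium reagent.

Step 19
Reactants: 23 (2R,3S,4S)-6-ethoxy-2-ethyl-2-hydroxy-3,4-(isopropylidenedioxy)-5,8-dimethoxy-3,4-dihydronaphthalen-1(2H)-one; 35 2-chloro-3-ethyl-5,7,8-trimethoxy-1,4-naphthoquinone
Product: 37 3-ethyl-5,7,8-trimethoxy-2-{[(2R,3S,4S)-6-ethoxy-2-ethyl-3,4-(isopropylidenedioxy)-5,8-dimethoxy-1-oxo-1,2,3,4-tetrahydronaphthalen-2-yl]oxy}-1,4-naphthoquinone, via potassium alkoxide 36 (not isolated)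
Conditions: KN(SiMe3)2 (1.05 equiv), THF, −78 °C; 35 (1.2 equiv), −78 to 0 °C
Reagents that add atoms: KN(SiMe3)2 C[Si](C)(C)[N-][Si](C)(C)C.[K+] (potassium of 36 only)
Why: Addition–elimination of an alkoxide on a 2-halo-1,4-naphthoquinone: the alkoxide adds to C2 of 35 and chloride leaves, the C2–O bond of 23 is never broken so configuration is retained, 23 has no enolisable hydrogen, and its α-ketol alkoxide is less basic than a plain tertiary alkoxide, which should disfavour deprotonation of the ethyl side chain of the quinone.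

Step 20
Reactants: 37 acetonide-protected ether
Product: 38 3-ethyl-5,7,8-trimethoxy-2-{[(2R,3S,4S)-6-ethoxy-2-ethyl-3,4-dihydroxy-5,8-dimethoxy-1-oxo-1,2,3,4-tetrahydronaphthalen-2-yl]oxy}-1,4-naphthoquinone
Conditions: AcOH/H2O/THF (3:1:1), 45 °C; crude product used at once
Reagents that add atoms: none
Why: Mild aqueous acid hydrolyses the benzylic acetonide, whereas the tertiary ether cannot ionise next to the C1 carbonyl group.

Step 21
Reactants: 38 diol ether
Product: 39 3-ethyl-5,7,8-trimethoxy-2-{[(2S)-6-ethoxy-2-ethyl-5,8-dimethoxy-1,3,4-trioxo-1,2,3,4-tetrahydronaphthalen-2-yl]oxy}-1,4-naphthoquinone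
Conditions: IBX (5 equiv), DMSO, rt
Reagents that add atoms: none
Why: IBX oxidation takes 1,2-diols to 1,2-diketones without C–C cleavage under neutral conditions, so the transient C4 ketone that still has a C3–H never meets a base able to expel the hydroxyquinone from C2, and the quinone half is already fully oxidised.

Step 22
Reactants: 39 hexaalkyl ether of the target
Product: 40 (S)-2-ethyl-2-[(3-ethyl-5,7,8-trihydroxy-1,4-dioxo-1,4-dihydronaphthalen-2-yl)oxy]-5,6,8-trihydroxynaphthalene-1,3,4(2H)-trione (CNP0325426.1)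
Conditions: BBr3 (15 equiv), CH2Cl2, −78 to 0 °C; then ice-water
Reagents that add atoms: none
Why: Boron tribromide ether cleavage should be chelation-assisted at all six sites, since four ethers are peri to a carbonyl group and the other two lie ortho to a position that becomes a boron phenolate, while the C2–O bond is safe because C2 is quaternary (no SN2) and flanked by two carbonyl groups (no ionisation) and the hindered, delocalised ether oxygen is a poor donor to boron.

Compound list
1 | 3-ethoxycyclohex-2-en-1-one | CCOC1=CC(=O)CCC1 | starting material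
2 | ethylmagnesium bromide | CC[Mg]Br | starting material
3 | bromomagnesium 3-ethoxy-1-ethylcyclohex-2-en-1-olate (racemic) | CCOC1=CC(CC)(O[Mg]Br)CCC1 | intermediate
4 | 3-ethylcyclohex-2-en-1-one | CCC1=CC(=O)CCC1 | intermediate
5 | (S)-3-ethyl-3-(4,4,5,5-tetramethyl-1,3,2-dioxaborolan-2-yl)cyclohexan-1-one | B1(OC(C)(C)C(C)(C)O1)[C@]2(CC)CCCC(=O)C2 | intermediate
6 | (R)-3-ethyl-3-hydroxycyclohexan-1-one | O[C@]1(CC)CCCC(=O)C1 | intermediate
7 | (R)-3-ethyl-3-(triethylsilyloxy)cyclohexan-1-one | CC[Si](CC)(CC)O[C@]1(CC)CCCC(=O)C1 | intermediate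
8 | 2,4,6-triisopropylbenzenesulfonylhydrazone of 7 (R at the carbinol carbon, C=N geometry not fixed) | CC[Si](CC)(CC)O[C@]1(CC)CCCC(=NNS(=O)(=O)c2c(C(C)C)cc(C(C)C)cc2C(C)C)C1 | intermediate
9 | hexacarbonylchromium | O=C=[Cr](=C=O)(=C=O)(=C=O)(=C=O)=C=O | starting material
10 | [(5R)-5-ethyl-5-(triethylsilyloxy)cyclohex-1-en-1-yl]lithium | CC[Si](CC)(CC)O[C@]1(CC)CCC=C([Li])C1 | intermediate
11 | lithium acylpentacarbonylchromate from 10 and 9 | CC[Si](CC)(CC)O[C@]1(CC)CCC=C(C1)C(O[Li])=[Cr](=C=O)(=C=O)(=C=O)(=C=O)=C=O | intermediate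
12 | pentacarbonyl{[(5R)-5-ethyl-5-(triethylsilyloxy)cyclohex-1-en-1-yl](methoxy)carbene}chromium | CC[Si](CC)(CC)O[C@]1(CC)CCC=C(C1)C(OC)=[Cr](=C=O)(=C=O)(=C=O)(=C=O)=C=O | intermediate
13 | ethoxyacetylene | C#COCC | starting material
14 | tricarbonylchromium π-complex of 15 (metal on ring B, written as two parts) | CC[Si](CC)(CC)O[C@]1(CC)CCc2c(O)c(OCC)cc(OC)c2C1.O=C=[Cr](=C=O)=C=O | intermediate
15 | (R)-6-ethoxy-2-ethyl-5-hydroxy-8-methoxy-2-(triethylsilyloxy)tetralin | CC[Si](CC)(CC)O[C@]1(CC)CCc2c(O)c(OCC)cc(OC)c2C1 | intermediate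
16 | (R)-6-ethoxy-2-ethyl-5,8-dimethoxy-2-(triethylsilyloxy)tetralin | CC[Si](CC)(CC)O[C@]1(CC)CCc2c(OC)c(OCC)cc(OC)c2C1 | intermediate
17 | (2R)-6-ethoxy-2-ethyl-5,8-dimethoxy-2-(triethylsilyloxy)tetralin-1-ol (C1 epimers) | CC[Si](CC)(CC)O[C@]1(CC)CCc2c(OC)c(OCC)cc(OC)c2C1O | intermediate
18 | (R)-6-ethoxy-2-ethyl-5,8-dimethoxy-2-(triethylsilyloxy)-3,4-dihydronaphthalen-1(2H)-one | CC[Si](CC)(CC)O[C@]1(CC)CCc2c(OC)c(OCC)cc(OC)c2C1=O | intermediate
19 | (2R)-4-bromo-6-ethoxy-2-ethyl-5,8-dimethoxy-2-(triethylsilyloxy)-3,4-dihydronaphthalen-1(2H)-one (C4 epimers) | CC[Si](CC)(CC)O[C@]1(CC)CC(Br)c2c(OC)c(OCC)cc(OC)c2C1=O | intermediate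
20 | (R)-6-ethoxy-2-ethyl-5,8-dimethoxy-2-(triethylsilyloxy)naphthalen-1(2H)-one | CC[Si](CC)(CC)O[C@]1(CC)C=Cc2c(OC)c(OCC)cc(OC)c2C1=O | intermediate
21 | (2R,3S,4S)-6-ethoxy-2-ethyl-3,4-dihydroxy-5,8-dimethoxy-2-(triethylsilyloxy)-3,4-dihydronaphthalen-1(2H)-one | CC[Si](CC)(CC)O[C@]1(CC)[C@@H](O)[C@@H](O)c2c(OC)c(OCC)cc(OC)c2C1=O | intermediate
22 | 3,4-O-isopropylidene derivative of 21 (2R,3S,4S) | CC[Si](CC)(CC)O[C@]1(CC)[C@H]3OC(C)(C)O[C@H]3c2c(OC)c(OCC)cc(OC)c2C1=O | intermediate
23 | (2R,3S,4S)-6-ethoxy-2-ethyl-2-hydroxy-3,4-(isopropylidenedioxy)-5,8-dimethoxy-3,4-dihydronaphthalen-1(2H)-one | O[C@]1(CC)[C@H]3OC(C)(C)O[C@H]3c2c(OC)c(OCC)cc(OC)c2C1=O | intermediate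
24 | 1,2,4-trimethoxybenzene | COc1ccc(OC)c(OC)c1 | starting material
25 | butanoic anhydride | CCCC(=O)OC(=O)CCC | starting material
26 | 1-(2,4,5-trimethoxyphenyl)butan-1-one | CCCC(=O)c1cc(OC)c(OC)cc1OC | intermediate
27 | tert-butyl bromoacetate | CC(C)(C)OC(=O)CBr | starting material
28 | lithium enolate of 26 | CCC=C(O[Li])c1cc(OC)c(OC)cc1OC | intermediate
29 | tert-butyl 3-(2,4,5-trimethoxybenzoyl)pentanoate (racemic) | CCC(CC(=O)OC(C)(C)C)C(=O)c1cc(OC)c(OC)cc1OC | intermediate
30 | 3-[(2,4,5-trimethoxyphenyl)methyl]pentanoic acid (racemic) | CCC(CC(=O)O)Cc1cc(OC)c(OC)cc1OC | intermediate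
31 | mixed anhydride of 30 and trifluoroacetic acid (racemic) | CCC(CC(=O)OC(=O)C(F)(F)F)Cc1cc(OC)c(OC)cc1OC | intermediate
32 | 3-ethyl-5,7,8-trimethoxy-3,4-dihydronaphthalen-1(2H)-one (racemic) | CCC1CC(=O)c2c(OC)c(OC)cc(OC)c2C1 | intermediate
33 | potassium salt of 34 | CCC1=C([O-])C(=O)c2c(OC)c(OC)cc(OC)c2C1=O.[K+] | intermediate
34 | 3-ethyl-2-hydroxy-5,7,8-trimethoxy-1,4-naphthoquinone | CCC1=C(O)C(=O)c2c(OC)c(OC)cc(OC)c2C1=O | intermediate
35 | 2-chloro-3-ethyl-5,7,8-trimethoxy-1,4-naphthoquinone | CCC1=C(Cl)C(=O)c2c(OC)c(OC)cc(OC)c2C1=O | intermediate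
36 | potassium alkoxide of 23 | [K+].[O-][C@]1(CC)[C@H]3OC(C)(C)O[C@H]3c2c(OC)c(OCC)cc(OC)c2C1=O | intermediate
37 | 3-ethyl-5,7,8-trimethoxy-2-{[(2R,3S,4S)-6-ethoxy-2-ethyl-3,4-(isopropylidenedioxy)-5,8-dimethoxy-1-oxo-1,2,3,4-tetrahydronaphthalen-2-yl]oxy}-1,4-naphthoquinone | CCC1=C(O[C@]2(CC)[C@H]3OC(C)(C)O[C@H]3c4c(OC)c(OCC)cc(OC)c4C2=O)C(=O)c5c(OC)c(OC)cc(OC)c5C1=O | intermediate
38 | 3-ethyl-5,7,8-trimethoxy-2-{[(2R,3S,4S)-6-ethoxy-2-ethyl-3,4-dihydroxy-5,8-dimethoxy-1-oxo-1,2,3,4-tetrahydronaphthalen-2-yl]oxy}-1,4-naphthoquinone | CCC1=C(O[C@]2(CC)[C@@H](O)[C@@H](O)c4c(OC)c(OCC)cc(OC)c4C2=O)C(=O)c5c(OC)c(OC)cc(OC)c5C1=O | intermediate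
39 | 3-ethyl-5,7,8-trimethoxy-2-{[(2S)-6-ethoxy-2-ethyl-5,8-dimethoxy-1,3,4-trioxo-1,2,3,4-tetrahydronaphthalen-2-yl]oxy}-1,4-naphthoquinone | CCC1=C(O[C@]2(CC)C(=O)C(=O)c4c(OC)c(OCC)cc(OC)c4C2=O)C(=O)c5c(OC)c(OC)cc(OC)c5C1=O | intermediate
40 | (S)-2-ethyl-2-[(3-ethyl-5,7,8-trihydroxy-1,4-dioxo-1,4-dihydronaphthalen-2-yl)oxy]-5,6,8-trihydroxynaphthalene-1,3,4(2H)-trione (CNP0325426.1) | CCC1=C(O[C@]2(CC)C(=O)C(=O)c3c(O)c(O)cc(O)c3C2=O)C(=O)c2c(O)c(O)cc(O)c2C1=O | target

Total step count: 22. Longest linear sequence: 16 steps (steps 1–12, then 19–22). The ring A fragment takes 6 steps (13–18).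

Steps most likely to fail

Step 6. The electron-rich alkyne may oligomerise at the metal. Alternatively, insertion may stop at a donor-stabilised dienylcarbene stage, so that CO uptake and ring closure do not follow. The fallback sets out from 12 and brings the C6 oxygen in as boron. Benzannulation of 12 with commercial 2-ethynyl-4,4,5,5-tetramethyl-1,3,2-dioxaborolane uses an electron-poor alkyne whose boryl group, as the larger substituent, goes next to the CO-derived carbon. With the same air work-up it should give (R)-2-ethyl-5-hydroxy-8-methoxy-6-(4,4,5,5-tetramethyl-1,3,2-dioxaborolan-2-yl)-2-(triethylsilyloxy)tetralin F1. Methylation (MeI, K2CO3) gives (R)-2-ethyl-5,8-dimethoxy-6-(4,4,5,5-tetramethyl-1,3,2-dioxaborolan-2-yl)-2-(triethylsilyloxy)tetralin F2. Oxidation with NaBO3·4H2O gives (R)-2-ethyl-6-hydroxy-5,8-dimethoxy-2-(triethylsilyloxy)tetralin F3. Ethylation (EtI, K2CO3) brings the material back to the route at 16.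

Step 19. The hindered alkoxide may act as a base or electron donor towards the quinone, by removing a proton from the ethyl side chain or by electron transfer, faster than it adds to C2. The fallback sets out from 22 and 35, uses no stoichiometric base and bypasses step 12. Halogen exchange on 35 (AgF, MeCN, rt) gives the more electrophilic 3-ethyl-2-fluoro-5,7,8-trimethoxy-1,4-naphthoquinone F4. Silyl ether 22 and F4 are then combined with catalytic fluoride (CsF or [Bu4N][Ph3SiF2], DMF, rt). The alkoxide is thereby released only in traces and consumed at once, with Si–F bond formation as the driving force. The sequence comes back to the route at 37.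

Step 9. Ionic bromination of ring B at C7, or loss of the silyl group under the HBr that is formed, may overtake hydrogen abstraction at C4. The fallback sets out from 18 and reaches the alkene through oxygen instead of bromine. Benzylic oxidation with t-BuOOH and catalytic Rh2(cap)4 (cap = caprolactamate) gives (R)-6-ethoxy-2-ethyl-5,8-dimethoxy-2-(triethylsilyloxy)-2,3-dihydronaphthalene-1,4-dione F5. Luche reduction (NaBH4, CeCl3·7H2O, MeOH, −78 °C) attacks the less hindered C4 carbonyl group. It gives (2R)-6-ethoxy-2-ethyl-4-hydroxy-5,8-dimethoxy-2-(triethylsilyloxy)-3,4-dihydronaphthalen-1(2H)-one F6. Dehydration with the Burgess reagent (toluene, 60 °C) comes back to the route at 20.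

Further compounds
F1 | step 6 | (R)-2-ethyl-5-hydroxy-8-methoxy-6-(4,4,5,5-tetramethyl-1,3,2-dioxaborolan-2-yl)-2-(triethylsilyloxy)tetralin | CC[Si](CC)(CC)O[C@]1(CC)CCc2c(O)c(B3OC(C)(C)C(C)(C)O3)cc(OC)c2C1
F2 | step 6 | (R)-2-ethyl-5,8-dimethoxy-6-(4,4,5,5-tetramethyl-1,3,2-dioxaborolan-2-yl)-2-(triethylsilyloxy)tetralin | CC[Si](CC)(CC)O[C@]1(CC)CCc2c(OC)c(B3OC(C)(C)C(C)(C)O3)cc(OC)c2C1
F3 | step 6 | (R)-2-ethyl-6-hydroxy-5,8-dimethoxy-2-(triethylsilyloxy)tetralin | CC[Si](CC)(CC)O[C@]1(CC)CCc2c(OC)c(O)cc(OC)c2C1
F4 | step 19 | 3-ethyl-2-fluoro-5,7,8-trimethoxy-1,4-naphthoquinone | CCC1=C(F)C(=O)c2c(OC)c(OC)cc(OC)c2C1=O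
F5 | step 9 | (R)-6-ethoxy-2-ethyl-5,8-dimethoxy-2-(triethylsilyloxy)-2,3-dihydronaphthalene-1,4-dione | CC[Si](CC)(CC)O[C@]1(CC)CC(=O)c2c(OC)c(OCC)cc(OC)c2C1=O
F6 | step 9 | (2R)-6-ethoxy-2-ethyl-4-hydroxy-5,8-dimethoxy-2-(triethylsilyloxy)-3,4-dihydronaphthalen-1(2H)-one (C4 epimers) | CC[Si](CC)(CC)O[C@]1(CC)CC(O)c2c(OC)c(OCC)cc(OC)c2C1=O
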